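The runs are simulated for an exercise, and the scatter is random.

The starting material left at the last reading of the autumn run, 40.5% after 50.0 min, is my clock, and the midnight run's 80.2% after 150 min is the second one.

| flask | starting material | solid reagent | temperature | remark | time |
|---|---|---|---|---|---|
| midnight | 0.75 M | 0.80 equiv | 55 °C | run made earlier |  |
| autumn | 0.75 M | 0.80 equiv | 75 °C | run made earlier |  |
| elm | 1.5 M | 0.800 equiv |  | at 60 °C until 6.0 min, from then on at 90 °C | 20 min |
| birch | 1.5 M | 0.800 equiv | 90 °C |  | 20 min |
| oak | 1.5 M | 0.800 equiv | 75 °C |  | 20 min |
| larch | 1.5 M | 0.800 equiv | 60 °C |  | 20 min |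

- midnight (time / min: target / %, starting material / %): 15.0: 0.5, 97.3; 30.0: 0.1, 95.5; 60.0: 0.4, 91.7; 80.0: 0.3, 88.6; 120: 1.0, 84.4; 150: 1.7, 80.2
- autumn (time / min: target / %, starting material / %): 6.00: 0.3, 90.2; 12.0: 1.3, 82.4; 20.0: 3.2, 70.7; 30.0: 4.7, 59.0; 40.0: 6.2, 48.6; 50.0: 8.6, 40.5

(scatter of a reading: 0.5 percentage points)

- given per volume of solution although it is solid: solid reagent
- the analysis behind the earlier runs scatters by 0.5 percentage points, standard deviation
- at the start none of the solid reagent is in solution

- the flask with the highest amount of target, in percent of the starting material charged ("all alike" if they lie within 1.5 percentage points) (elm / birch / oak / larch / all alike)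
- final target, as a percentage of the starting material charged, in elm
- final target, as a percentage of the starting material charged, in birch
- final target, as a percentage of the starting material charged, in oak
- final target, as a percentage of the starting material charged, in larch

Read as first-order loss, these two leftovers give me rate constants for each bath:

k at 55 °C: 0.00147 min⁻¹
k at 75 °C: 0.0181 min⁻¹
Ea: 119 kJ mol⁻¹
k at 60 °C: 0.00283 min⁻¹
k at 90 °C: 0.0990 min⁻¹

Target shows a lag, an induction period: 0.3% after 6.00 min in the autumn run. So I take it to come by a second step and to grow with the square of conversion x. I carry one number: from the last autumn reading, 0.243 is the lag coefficient, target divided by the square of conversion. The last midnight reading gives 0.434, larger, but its target carries a scatter of 0.5 percentage points.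

The loose bounds are nothing and x itself, at one target per starting material. Tightened by assumption, my floor keeps the coefficient unchanged, as if 1.5 M brought nothing over 0.75 M. The ceiling is twice that, if the second step goes with c(starting material), here 1.5 M against 0.75 M.

birch: x 86.2%, target 18.0% to 36.1%
elm: x 75.4%, target 13.8% to 27.6%
oak: x 30.3%, target 2.24% to 4.47%
larch: x 5.51%, target 0.0737% to 0.147%

I commit to birch, whose reckoned x is higher than that of the other flasks.

The forecast names birch, with 20% in elm, 26% in birch, 5.5% in oak and 0.2% in larch, holding that “Target versus conversion is nearly the same at both temperatures”. Its elm and birch lie inside my brackets; its oak stands above my ceiling, and its larch too.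

The flasks give birch as highest: elm 13.9%, birch 20.7%, oak 2.87%, larch 0.212%. Elm sits at its floor, and larch stands above its ceiling.

    starting material → intermediate (k = 0.00150 s⁻¹, Ea = 117 kJ mol⁻¹)
    partner + intermediate → target (k = 7.80 × 10⁻⁴ M⁻¹ s⁻¹, Ea = 76.0 kJ mol⁻¹)
    solid reagent ⇌ partner, rate k3*(cs3 - [partner]) while solid is left; crystals form when [partner] > cs3 (solubility = 0.980 M, k = 0.00840 s⁻¹)
    starting material + target → side product (k = 0.00260 M⁻¹ s⁻¹, Ea = 78.0 kJ mol⁻¹)
    (constants at 90 °C)

At its end, birch gives a lag coefficient of 0.261, against 0.243 from autumn. The neighbour is larch at 85 °C, with the same amounts and time. The same reckoning gives k 0.0571 min⁻¹, x 68.1%, and target 11.2% to 22.5%. That flask keeps 30% of its starting material, where my clock left 31.9%, and it holds 11.7% target, a coefficient of 0.239.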